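**Retrosynthetic overview**
1. Scolopendrine comes from its 4'-O-benzyl ether by a final hydrogenolysis. Both benzene rings are bought, and the pyridone is the only ring built.
2. The C8–O bond and the sulfate come from an N→C8 sulfate migration in an O-sulfated 1,4-dihydroxy-3,4-dihydroquinolin-2-one. Loss of the C4 oxygen then aromatises the ring, and the C8 oxygen is a former nitro oxygen.
3. The N1–C2 ring closure comes from partial reduction and lactamisation of a 2-nitroaryl β-hydroxy-α-methoxy ester.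
4. The C7–CH2 bond comes from a Negishi coupling of the aryl bromide and O-benzylvanillylzinc chloride.
5. The C3–C4 bond comes from an aldol addition of methyl methoxyacetate to 4-bromo-2-nitrobenzaldehyde.

Assumption: the target has no stereocentre, so no enantiocontrol is needed; the C3/C4 centres of 4 and 7–11 are carried as diastereomer mixtures and erased in step 4; sulfate half-esters are handled as Bu3NH+ salts but drawn and counted as free acids.

**Step 1**
Reactants: 1 4-bromo-2-nitrobenzaldehyde; 2 methyl methoxyacetate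
Product: 4 methyl 3-(4-bromo-2-nitrophenyl)-3-hydroxy-2-methoxypropanoate (syn/anti racemates), via lithium ester enolate 3 (not isolated)
Conditions: LDA (1.1 equiv), 2, THF, −78 °C, 30 min; 1, −78 °C, 1 h; sat. aq. NH4Cl
Reagents that add atoms: none
Why: Aldol addition, in which the kinetic lithium enolate of the α-alkoxy ester adds quickly to the very electrophilic, non-enolisable aldehyde at −78 °C; the two new stereocentres need no control because both become sp2 in step 4, and stopping at the sp3 aldol avoids the E/Z problem a cinnamate would cause in the lactamisation.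

**Step 2**
Reactants: 4 methyl 3-(4-bromo-2-nitrophenyl)-3-hydroxy-2-methoxypropanoate; 5 4-(benzyloxy)-3-methoxybenzyl chloride
Product: 7 methyl 3-{4-[4-(benzyloxy)-3-methoxybenzyl]-2-nitrophenyl}-3-hydroxy-2-methoxypropanoate (syn/anti racemates), via benzylic zinc chloride 6 (not isolated)
Conditions: 5, Zn dust, LiCl, THF, 25 °C, solution decanted from excess Zn; 4, Pd(OAc)2 (2 mol %), SPhos (4 mol %), THF, 25 °C (2.2 equiv of 6)
Reagents that add atoms: none
Why: Negishi sp2–sp3 cross-coupling, in which the LiCl-assisted benzylic zinc chloride tolerates ester, nitro and (under Pd/SPhos) the free hydroxyl, and the electron-poor aryl bromide undergoes fast oxidative addition; no stereocentre is touched.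

**Step 3**
Reactants: 7 methyl 3-{4-[4-(benzyloxy)-3-methoxybenzyl]-2-nitrophenyl}-3-hydroxy-2-methoxypropanoate
Product: 9 7-[4-(benzyloxy)-3-methoxybenzyl]-1,4-dihydroxy-3-methoxy-3,4-dihydroquinolin-2(1H)-one (cis/trans racemates), via aryl hydroxylamine 8 (not isolated)
Conditions: Zn dust (2.5 equiv), NH4Cl, THF/H2O, 0 → 25 °C, dark
Reagents that add atoms: none
Why: Reductive cyclisation, in which buffered Zn/NH4Cl stops the nitro reduction at ArNHOH and its α-effect nitrogen closes on the freely rotating methyl ester (6-exo-trig lactamisation), giving the cyclic hydroxamic acid with N1–C2 formed and one nitro oxygen kept on nitrogen.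

**Step 4**
Reactants: 9 7-[4-(benzyloxy)-3-methoxybenzyl]-1,4-dihydroxy-3-methoxy-3,4-dihydroquinolin-2(1H)-one
Product: 12 7-[4-(benzyloxy)-3-methoxybenzyl]-3-methoxy-2-oxo-1,2-dihydroquinolin-8-yl hydrogen sulfate, via N-O/C4-O bis-sulfate 10 (not isolated), via rearranged 4,8-bis-sulfate 11 (not isolated)
Conditions: Bu3N·SO3 (2.5 equiv), MeCN, 25 → 70 °C; then DBU (3 equiv), 25 → 50 °C; isolated as the Bu3NH+ salt
Reagents that add atoms: tributylsulfoammonium betaine (Bu3N·SO3), CCCC[N+](CCCC)(CCCC)S(=O)(=O)[O-]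
Why: Proposed new method: an N→C8 sulfate shift on a ring-locked N-aryl hydroxamic acid coupled to aromatisation, in which Bu3N·SO3 sulfates the acidic N–OH and the C4–OH, the half-chair of the still saturated lactam lets the pyramidal N–OSO3− bond tilt out of the arene plane so that it overlaps with the aryl π system and ionises (Bu3NH+ hydrogen-bonds the leaving sulfate), the tight N-acyl-N-arylnitrenium/sulfate pair (or the equivalent asynchronous [3,3] shift through O=S–O–N–C8a=C8) collapses at the only free ortho carbon C8 and tautomerises to the NH lactam 11, and DBU added only after the shift expels the C4 sulfate by E1cB, so one pot forms the C8–O bond, places the sulfate on the correct oxygen without a free 8-OH and erases both stereocentres; the closest known reaction type is the ortho rearrangement of acyclic N-aryl-N-(sulfonyloxy or sulfonatooxy)amides and of arylhydroxylamine O-sulfonates (the Boyland–Sims intermediate), not yet shown on cyclic hydroxamic acids.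

**Step 5**
Reactants: 12 7-[4-(benzyloxy)-3-methoxybenzyl]-3-methoxy-2-oxo-1,2-dihydroquinolin-8-yl hydrogen sulfate
Product: 13 scolopendrine
Conditions: H2 (1 atm), 10 % Pd/C, MeOH, 25 °C; Dowex 50W (H+), 0 °C, freeze-dry
Reagents that add atoms: none
Why: Catalytic hydrogenolysis of the aryl benzyl ether, to which aryl sulfate salts, the diarylmethane and the aromatic 2-quinolone are inert at 1 atm; brief cold H+ exchange gives the free hydrogen sulfate.

**Compound list**
1 | 4-bromo-2-nitrobenzaldehyde | O=Cc1ccc(Br)cc1[N+](=O)[O-] | starting material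
2 | methyl methoxyacetate | COCC(=O)OC | starting material
3 | lithium enolate of methyl methoxyacetate | [Li+].[O-]C(OC)=COC | intermediate
4 | methyl 3-(4-bromo-2-nitrophenyl)-3-hydroxy-2-methoxypropanoate (syn/anti racemates) | COC(=O)C(OC)C(O)c1ccc(Br)cc1[N+](=O)[O-] | intermediate
5 | 4-(benzyloxy)-3-methoxybenzyl chloride | COc1cc(CCl)ccc1OCc1ccccc1 | starting material
6 | [4-(benzyloxy)-3-methoxybenzyl]zinc chloride (LiCl complex) | COc1cc(C[Zn]Cl)ccc1OCc1ccccc1 | intermediate
7 | methyl 3-{4-[4-(benzyloxy)-3-methoxybenzyl]-2-nitrophenyl}-3-hydroxy-2-methoxypropanoate (syn/anti racemates) | COC(=O)C(OC)C(O)c1ccc(Cc2ccc(OCc3ccccc3)c(OC)c2)cc1[N+](=O)[O-] | intermediate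
8 | methyl 3-{4-[4-(benzyloxy)-3-methoxybenzyl]-2-(hydroxyamino)phenyl}-3-hydroxy-2-methoxypropanoate | COC(=O)C(OC)C(O)c1ccc(Cc2ccc(OCc3ccccc3)c(OC)c2)cc1NO | intermediate
9 | 7-[4-(benzyloxy)-3-methoxybenzyl]-1,4-dihydroxy-3-methoxy-3,4-dihydroquinolin-2(1H)-one (cis/trans racemates) | COC1C(O)c2ccc(Cc3ccc(OCc4ccccc4)c(OC)c3)cc2N(O)C1=O | intermediate
10 | 7-[4-(benzyloxy)-3-methoxybenzyl]-3-methoxy-1,4-bis(sulfooxy)-3,4-dihydroquinolin-2(1H)-one | COC1C(OS(=O)(=O)O)c2ccc(Cc3ccc(OCc4ccccc4)c(OC)c3)cc2N(OS(=O)(=O)O)C1=O | intermediate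
11 | 7-[4-(benzyloxy)-3-methoxybenzyl]-3-methoxy-4,8-bis(sulfooxy)-3,4-dihydroquinolin-2(1H)-one | COC1C(OS(=O)(=O)O)c2ccc(Cc3ccc(OCc4ccccc4)c(OC)c3)c(OS(=O)(=O)O)c2NC1=O | intermediate
12 | 7-[4-(benzyloxy)-3-methoxybenzyl]-3-methoxy-2-oxo-1,2-dihydroquinolin-8-yl hydrogen sulfate | COc1cc(Cc2ccc3cc(OC)c(=O)[nH]c3c2OS(=O)(=O)O)ccc1OCc1ccccc1 | intermediate
13 | scolopendrine, 7-(4-hydroxy-3-methoxybenzyl)-3-methoxy-2-oxo-1,2-dihydroquinolin-8-yl hydrogen sulfate (achiral) | COc1cc(Cc2ccc3cc(OC)c(=O)[nH]c3c2OS(=O)(=O)O)ccc1O | target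

Total step count: 5. Longest linear sequence: 5 (1 → 4 → 7 → 9 → 12 → 13).

**Steps most likely to fail**

**Step 4 (the proposed new step).**
- The N–O bond may stay too close to the arene plane to ionise.
- The sulfate may return at C6 instead of C8.
- Loss of C4–H from the nitrenium could give a 4-oxygenated quinolone.
- The pendant electron-rich arene could capture C8.

The fallback uses known chemistry, the Boyland–Sims persulfate oxidation of an aniline. It sets out from 7 and comes back at 12. Compound 7 is treated with MsCl/Et3N (CH2Cl2, 0 °C) to give the benzylic mesylate F1. DBU eliminates this by E1cB to methyl (Z)-3-{4-[4-(benzyloxy)-3-methoxybenzyl]-2-nitrophenyl}-2-methoxyacrylate F2. Fe/NH4Cl (EtOH/H2O, 70 °C) gives the (Z)-2-aminocinnamate F3, whose aryl group is trans to the ester, so it cannot lactamise. K2S2O8 in aq. KOH/acetone at 20 °C puts the sulfate on the only free ortho carbon and saponifies the ester, giving the (Z)-amino acid sulfate F4. Irradiation at 365 nm in aqueous MeOH at pH 5–6 gives the (E)-amino acid sulfate F5, which lactamises spontaneously to 12.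

**Step 3.**
- Over-reduction may give the aniline and hence the NH lactam.
- Azoxy coupling may occur.

The fallback builds the N–O bond by oxidation instead of partial reduction. It sets out from 7 and comes back at 9. Fe/NH4Cl (EtOH/H2O, 70 °C) reduces 7 fully to the aniline ester F6, which closes to the NH lactam 7-[4-(benzyloxy)-3-methoxybenzyl]-4-hydroxy-3-methoxy-3,4-dihydroquinolin-2(1H)-one F7. N,O-bis(trimethylsilyl)acetamide converts it to the bis(trimethylsilyl) lactim ether F8. Oxidation with the oxodiperoxymolybdenum–DMF complex (CH2Cl2, 25 °C) and an EDTA/MeOH work-up gives 9.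

**Step 2.**
- The free hydroxyl may protonate 6.
- The electron-rich benzylic zinc may undergo Wurtz homocoupling.
- The nitro group may interfere.

The fallback reverses the polarity of the coupling. It sets out from 4 (with 5) and comes back at 7. Miyaura borylation of 4 (B2pin2, PdCl2(dppf), KOAc, dioxane, 80 °C) gives the aryl pinacol boronate F9. This is joined to benzyl chloride 5 by Suzuki–Miyaura coupling (PdCl2(dppf), K3PO4, THF/H2O, 60 °C) to give 7.

**Further compounds**
F1 | step 4 | methyl 3-{4-[4-(benzyloxy)-3-methoxybenzyl]-2-nitrophenyl}-2-methoxy-3-(methylsulfonyloxy)propanoate | COC(=O)C(OC)C(OS(C)(=O)=O)c1ccc(Cc2ccc(OCc3ccccc3)c(OC)c2)cc1[N+](=O)[O-]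
F2 | step 4 | methyl (Z)-3-{4-[4-(benzyloxy)-3-methoxybenzyl]-2-nitrophenyl}-2-methoxyacrylate | COC(=O)/C(OC)=C/c1ccc(Cc2ccc(OCc3ccccc3)c(OC)c2)cc1[N+](=O)[O-]
F3 | step 4 | methyl (Z)-3-{2-amino-4-[4-(benzyloxy)-3-methoxybenzyl]phenyl}-2-methoxyacrylate | COC(=O)/C(OC)=C/c1ccc(Cc2ccc(OCc3ccccc3)c(OC)c2)cc1N
F4 | step 4 | (Z)-3-{2-amino-4-[4-(benzyloxy)-3-methoxybenzyl]-3-(sulfooxy)phenyl}-2-methoxyacrylic acid | OC(=O)/C(OC)=C/c1ccc(Cc2ccc(OCc3ccccc3)c(OC)c2)c(OS(=O)(=O)O)c1N
F5 | step 4 | (E)-3-{2-amino-4-[4-(benzyloxy)-3-methoxybenzyl]-3-(sulfooxy)phenyl}-2-methoxyacrylic acid | OC(=O)/C(OC)=C\c1ccc(Cc2ccc(OCc3ccccc3)c(OC)c2)c(OS(=O)(=O)O)c1N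
F6 | step 3 | methyl 3-{2-amino-4-[4-(benzyloxy)-3-methoxybenzyl]phenyl}-3-hydroxy-2-methoxypropanoate | COC(=O)C(OC)C(O)c1ccc(Cc2ccc(OCc3ccccc3)c(OC)c2)cc1N
F7 | step 3 | 7-[4-(benzyloxy)-3-methoxybenzyl]-4-hydroxy-3-methoxy-3,4-dihydroquinolin-2(1H)-one | COC1C(O)c2ccc(Cc3ccc(OCc4ccccc4)c(OC)c3)cc2NC1=O
F8 | step 3 | 7-[4-(benzyloxy)-3-methoxybenzyl]-3-methoxy-2,4-bis(trimethylsilyloxy)-3,4-dihydroquinoline | COC1C(O[Si](C)(C)C)c2ccc(Cc3ccc(OCc4ccccc4)c(OC)c3)cc2N=C1O[Si](C)(C)C
F9 | step 2 | methyl 3-hydroxy-2-methoxy-3-[2-nitro-4-(4,4,5,5-tetramethyl-1,3,2-dioxaborolan-2-yl)phenyl]propanoate | COC(=O)C(OC)C(O)c1ccc(B2OC(C)(C)C(C)(C)O2)cc1[N+](=O)[O-]
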